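# Proposed synthesis of (R)-1-(2,5-dihydroxy-3-methoxyphenyl)tridecan-2-yl acetate (9)

Ring atoms are numbered C1 (chain), C2 (OH), C3 (OMe), C4 (H), C5 (OH), C6 (H). Chain atoms are C1′ (benzylic CH2), C2′ (stereocenter) and C3′–C13′.

## The problem

Target 9 is a methoxyhydroquinone joined through C1 to an unbranched C13 chain. Its only stereocenter is C2′, which CIP analysis of the given SMILES assigns as R, and C2′ carries the only ester. The ring is 1,2,3,5-substituted, with the chain ortho to the C2 hydroxyl but meta to both other oxygens. Directed metalation of this oxygen pattern would go to C4, between two oxygens, so the C1–C2 ortho relation has to come from the building block. C2′ sits between two methylene groups (C1′ and C3′), so a ketone reduction would have little to discriminate, and there is no second stereocenter to relay from. The acetate is on the secondary oxygen while both phenols are free. Acetylation at the end would hit the phenols first, so the ester must be in place before the phenols are released. The hydroquinone autoxidises to quinone 8, fastest in base. A C2 phenoxide is also placed for O-to-O acetyl transfer through a seven-membered transition state, so the last steps must be neutral and reductive.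

Two features open the plan. C2′ is the carbinol carbon of an ester of a dialkyl carbinol with two unbranched CH2 substituents, so it is the carbon of a 1-acetoxyalkyl radical that a chiral nickel catalyst can couple enantioconvergently. The ring, with the C5 oxygen removed, is an ortho-alkyl guaiacol whose only free position para to the phenol is C5.

## Retrosynthesis

**9 to 8.** No skeletal bond is cut; the two phenolic O–H bonds are traced back to the quinone carbonyls of 8. This puts the last purification at the stable, chromatographable quinone and leaves a neutral two-electron reduction as the final operation. The forward step must reduce the quinone without base, so that the acetate neither migrates nor hydrolyses.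

**8 to 7.** The C5–O bond is cut. Adding this oxygen late makes the ring of 7 a simple 2,6-disubstituted phenol. Both ortho positions are blocked (C1 by the chain, C3 by OMe), so a phenol-to-para-quinone oxidation has only C5 to attack. Carrying both oxygens from the start would need two protecting groups and a longer arene synthesis. Precursor 7 has one oxygen less and is not air-sensitive.

**7 to 6.** The O–benzyl bond is cut. The phenol must be masked in step 3, and benzyl is chosen because its removal is a neutral hydrogenolysis. C2′ is homobenzylic, not benzylic, so its C–O bond is safe under hydrogen.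

**6 to 3 and 4, through 5.** The C2′–C3′ bond and the C2′O–acetyl bond are cut together. This leaves three achiral pieces: aldehyde 3 (C1′ and C2′), terminal olefin 4 (C3′–C13′) and an acetyl donor. Racemic 5, the adduct of 3 and the acetyl donor, is funnelled into one configuration by the catalyst. The neighbouring cut, C1′–C2′, would need a benzylic metal partner. That is outside the nucleophile class of this coupling and is reactive enough for an uncatalysed, racemic substitution. The chosen cut forms the C–C bond, the stereocenter and the secondary acetate in one operation, so no free secondary alcohol ever needs selective acylation.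

**3 to 2 to 1.** The C2′=O carbon is traced to the internal alkene carbon of allyl ether 2 (oxidative cleavage removes the terminal carbon), and 2 to commercial o-eugenol 1 by O-benzylation. In 1 the three-carbon unit already sits on the carbon ortho to the phenol and meta to the methoxy group, so the ring regiochemistry is bought with the starting material.

## Roads not taken

**Alternative 1:** the most obvious cut, C1–C1′, joining an aryl metal to a terminal epoxide. 2,5-Bis(benzyloxy)-1-bromo-3-methoxybenzene A1 would be metalated and opened onto (R)-2-undecyloxirane A2 under copper catalysis. This gives (R)-1-[2,5-bis(benzyloxy)-3-methoxyphenyl]tridecan-2-ol A3, which would then be acetylated and debenzylated. The stereocenter is bought or resolved rather than made: a hydrolytic kinetic resolution to A2 discards half the material. A1 needs its own multistep preparation, because metalation of the parent ring goes to C4. The acetate needs a separate step. The chosen plan makes C2′, the C2′–C3′ bond and the ester in one catalytic step from achiral inputs.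

**Alternative 2:** a biosynthesis-like late oxygenation at C2. The ring of 9 hides a 5-alkylresorcinol (chain at C1, oxygens at C3 and C5), as expected from a 3-hydroxytetradecanoyl starter unit. (R)-1-(3-Hydroxy-5-methoxyphenyl)tridecan-2-yl acetate A4 would be oxidised para to its phenol to give 8. Here the para carbon (C2) is flanked by the methoxy group and the chain, so attack at the open ortho carbons competes. A4 also needs desymmetrisation of a 3,5-dioxygenated arene, a longer run-up than the three steps from 1 to 6. The chosen precursor 7 offers the oxidant an unhindered para position.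

**Alternative 3:** the C1–C1′ cut by a radical, from the chiral pool. (R)-3-Acetoxytetradecanoic acid A5 would be decarboxylated with silver(I) and persulfate in the presence of 2-methoxy-1,4-benzoquinone A6, giving 8 in one C–C bond-forming step. The nucleophilic primary radical adds to both carbons of the unsubstituted double bond of A6. It prefers the carbon β to the more electron-poor carbonyl, which leads to the 2,5-isomer (R)-1-(4-methoxy-3,6-dioxocyclohexa-1,4-dien-1-yl)tridecan-2-yl acetate A7. The route is the shortest on paper but leaves the ring connectivity, the first problem of the target, uncontrolled, and 8 and A7 would be hard to separate.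

Key step: step 3

Assumption: the sense of induction in step 3 is set by the catalyst alone. The bis(oxazoline) antipode that gives (R)-6 is used, and which antipode that is would be fixed on a model aldehyde.

## Route

Step 1
Reactants: 1 o-eugenol (2-allyl-6-methoxyphenol)
Product: 2 1-allyl-2-(benzyloxy)-3-methoxybenzene
Conditions: BnBr, K2CO3, DMF, rt
Reagents that add atoms: benzyl bromide, BrCc1ccccc1
Why: Williamson etherification of the phenol; the benzyl ether masks the oxygen through step 3 and is removable under neutral conditions.

Step 2
Reactants: 2 1-allyl-2-(benzyloxy)-3-methoxybenzene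
Product: 3 2-[2-(benzyloxy)-3-methoxyphenyl]acetaldehyde
Conditions: OsO4 (2 mol%), NaIO4, 2,6-lutidine, dioxane/H2O, rt; used at once
Reagents that add atoms: osmium tetroxide, O=[Os](=O)(=O)=O (catalytic oxygen carrier); sodium periodate, [Na+].[O-]I(=O)(=O)=O (terminal oxidant)
Why: Lemieux–Johnson cleavage of the terminal alkene, with lutidine suppressing over-oxidation; the aryl ethers are inert and the electron-rich ring is not touched.

Step 3
Reactants: 3 2-[2-(benzyloxy)-3-methoxyphenyl]acetaldehyde; 4 1-undecene
Product: 6 (R)-1-[2-(benzyloxy)-3-methoxyphenyl]tridecan-2-yl acetate, via racemic 1-bromoalkyl acetate 5 (not isolated)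
Conditions: (i) AcBr, ZnBr2 (1 mol%), CH2Cl2, −20 → 0 °C, then evaporation; (ii) 4, NiBr2·glyme (10 mol%), chiral methylene-bridged bis(oxazoline) L* (12 mol%), (EtO)2MeSiH, K3PO4·H2O, DMA/Et2O, 0 °C
Reagents that add atoms: acetyl bromide, CC(Br)=O
Why: Acetyl bromide adds across the C=O of 3 (O-acylation, bromide return) to give racemic 5, in which C2′ already carries the acetoxy group of the target. A bis(oxazoline)nickel hydride, formed from the nickel(II) salt with the silane and phosphate, inserts olefin 4 with anti-Markovnikov regiochemistry to give a primary undecylnickel species. Low-valent nickel abstracts bromine from either enantiomer of 5, so both give the same planar 1-acetoxyalkyl radical and the configuration of 5 is erased. Capture of this radical by the chiral alkylnickel complex and reductive elimination form the C2′–C3′ bond; the closest known reaction type is the nickel-catalysed enantioconvergent reductive hydroalkylation of olefins with racemic 1-haloalkyl esters, which gives esters of dialkyl carbinols with two unbranched substituents. No ring is closed. The new stereocenter C2′ is controlled by the catalyst alone: the acetate carbonyl can bind nickel and the ligand antipode decides which face of the radical couples, chosen here for R. The step needs linear hydrometalation, which the unhindered terminal olefin secures. It also needs C–Br activation to outrun loss of HBr to the styryl acetate, which the low temperature and the non-ionising radical pathway favour.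

Step 4
Reactants: 6 (R)-1-[2-(benzyloxy)-3-methoxyphenyl]tridecan-2-yl acetate
Product: 7 (R)-1-(2-hydroxy-3-methoxyphenyl)tridecan-2-yl acetate
Conditions: H2 (1 atm), 10% Pd/C, EtOAc, rt
Reagents that add atoms: none
Why: Hydrogenolysis of the aryl benzyl ether under neutral conditions; the homobenzylic C2′–O bond and the acetate are not affected, so C2′ keeps its configuration.

Step 5
Reactants: 7 (R)-1-(2-hydroxy-3-methoxyphenyl)tridecan-2-yl acetate
Product: 8 (R)-1-(5-methoxy-3,6-dioxocyclohexa-1,4-dien-1-yl)tridecan-2-yl acetate
Conditions: Fremy's salt (2.5 equiv), aq. KH2PO4, acetone/H2O, 0 °C → rt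
Reagents that add atoms: potassium nitrosodisulfonate (Fremy's salt), [K+].[K+].[O]N(S([O-])(=O)=O)S([O-])(=O)=O
Why: Teuber oxidation of a phenol to the para-quinone; both ortho positions are blocked, so the phenoxyl radical is trapped at C5, and the buffered, near-neutral medium leaves the acetate in place.

Step 6
Reactants: 8 (R)-1-(5-methoxy-3,6-dioxocyclohexa-1,4-dien-1-yl)tridecan-2-yl acetate
Product: 9 (R)-1-(2,5-dihydroxy-3-methoxyphenyl)tridecan-2-yl acetate
Conditions: sat. aq. Na2S2O4, EtOAc, rt, under Ar; degassed work-up, no chromatography
Reagents that add atoms: none
Why: Dithionite reduction of a quinone to its hydroquinone is fast, neutral and biphasic, so the product is isolated by phase separation without base or silica, and the ester and C2′ are untouched.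

## Compound list

1 | o-eugenol (2-allyl-6-methoxyphenol) | C=CCc1cccc(OC)c1O | starting material
2 | 1-allyl-2-(benzyloxy)-3-methoxybenzene | C=CCc1cccc(OC)c1OCc1ccccc1 | intermediate
3 | 2-[2-(benzyloxy)-3-methoxyphenyl]acetaldehyde | O=CCc1cccc(OC)c1OCc1ccccc1 | intermediate
4 | 1-undecene | C=CCCCCCCCCC | starting material
5 | racemic 1-bromo-2-[2-(benzyloxy)-3-methoxyphenyl]ethyl acetate | CC(=O)OC(Br)Cc1cccc(OC)c1OCc1ccccc1 | intermediate (not isolated)
6 | (R)-1-[2-(benzyloxy)-3-methoxyphenyl]tridecan-2-yl acetate | CCCCCCCCCCC[C@H](Cc1cccc(OC)c1OCc1ccccc1)OC(C)=O | intermediate
7 | (R)-1-(2-hydroxy-3-methoxyphenyl)tridecan-2-yl acetate | CCCCCCCCCCC[C@H](Cc1cccc(OC)c1O)OC(C)=O | intermediate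
8 | (R)-1-(5-methoxy-3,6-dioxocyclohexa-1,4-dien-1-yl)tridecan-2-yl acetate | CCCCCCCCCCC[C@H](CC1=CC(=O)C=C(OC)C1=O)OC(C)=O | intermediate
9 | (R)-1-(2,5-dihydroxy-3-methoxyphenyl)tridecan-2-yl acetate | CCCCCCCCCCC[C@H](Cc1cc(O)cc(OC)c1O)OC(C)=O | target

## Step count and risks

Total steps: 6. Longest linear sequence: 6 (1 to 9); olefin 4 and the acetyl donor enter in step 3.

**Step 3 (key step).** Two things are most likely to go wrong. First, enantioselectivity may erode because the small acetyl group differentiates the faces of the radical less well than a larger acyl group would. Second, the bromo acetate may be lost before coupling, either by elimination of HBr to the conjugated styryl acetate or by attack of the ortho benzyloxy oxygen on the ionised carbon with loss of the benzyl group.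

The fallback sets out from 2 and returns at 6, building C2′ by a different bond. Epoxidation of 2 with mCPBA should give racemic 2-{[2-(benzyloxy)-3-methoxyphenyl]methyl}oxirane F1. Hydrolytic kinetic resolution with the (salen)Co(III) acetate antipode that leaves the (S)-epoxide should give (S)-2-{[2-(benzyloxy)-3-methoxyphenyl]methyl}oxirane F2; by the usual correlation for 2-alkyloxiranes this is the (S,S)-catalyst. Copper(I)-catalysed opening at the terminal carbon with decylmagnesium bromide should give (R)-1-[2-(benzyloxy)-3-methoxyphenyl]tridecan-2-ol F3, since the stereocenter is not touched. Acetylation with Ac2O, pyridine and DMAP then gives 6.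

**Step 2.** The aldehyde has a doubly activated CH2 (benzylic and α to the carbonyl). Enolisation during the aqueous oxidative reaction can lead to self-aldol condensation, air oxidation or further cleavage of the enol.

The fallback sets out from 2 and returns at 3 through an isolable intermediate. Dihydroxylation (OsO4 cat., NMO) should give racemic 3-[2-(benzyloxy)-3-methoxyphenyl]propane-1,2-diol F4, which can be purified and stored. Glycol cleavage with silica-supported NaIO4 in CH2Cl2, followed by filtration, then delivers a dry solution of 3 that goes directly into step 3.

**Step 5.** The oxidation may not stop cleanly at the para-quinone. The lipophilic chain may slow conversion in the aqueous medium. The quinone may also tautomerise towards a quinone methide at C1′, with loss of the acetate.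

The fallback sets out from 7 and returns at 9, bypassing 8. Bromination para to the phenol (NBS, MeCN, 0 °C) should give (R)-1-(5-bromo-2-hydroxy-3-methoxyphenyl)tridecan-2-yl acetate F5. Miyaura borylation (B2pin2, Pd(dppf)Cl2, KOAc, dioxane) should give (R)-1-[2-hydroxy-3-methoxy-5-(4,4,5,5-tetramethyl-1,3,2-dioxaborolan-2-yl)phenyl]tridecan-2-yl acetate F6. Oxidation of the C–B bond (NaBO3·4H2O, THF/H2O, rt) gives 9. Any 8 formed by air would be returned to 9 by the dithionite wash of step 6.

## Further compounds

F1 | step 3 | racemic 2-{[2-(benzyloxy)-3-methoxyphenyl]methyl}oxirane | C1C(Cc2cccc(OC)c2OCc2ccccc2)O1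
F2 | step 3 | (S)-2-{[2-(benzyloxy)-3-methoxyphenyl]methyl}oxirane | C1[C@H](Cc2cccc(OC)c2OCc2ccccc2)O1
F3 | step 3 | (R)-1-[2-(benzyloxy)-3-methoxyphenyl]tridecan-2-ol | CCCCCCCCCCC[C@H](Cc1cccc(OC)c1OCc1ccccc1)O
F4 | step 2 | racemic 3-[2-(benzyloxy)-3-methoxyphenyl]propane-1,2-diol | OCC(O)Cc1cccc(OC)c1OCc1ccccc1
F5 | step 5 | (R)-1-(5-bromo-2-hydroxy-3-methoxyphenyl)tridecan-2-yl acetate | CCCCCCCCCCC[C@H](Cc1cc(Br)cc(OC)c1O)OC(C)=O
F6 | step 5 | (R)-1-[2-hydroxy-3-methoxy-5-(4,4,5,5-tetramethyl-1,3,2-dioxaborolan-2-yl)phenyl]tridecan-2-yl acetate | CCCCCCCCCCC[C@H](Cc1cc(B2OC(C)(C)C(C)(C)O2)cc(OC)c1O)OC(C)=O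
A1 | alternative 1 | 2,5-bis(benzyloxy)-1-bromo-3-methoxybenzene | COc1cc(OCc2ccccc2)cc(Br)c1OCc1ccccc1
A2 | alternative 1 | (R)-2-undecyloxirane | CCCCCCCCCCC[C@@H]1CO1
A3 | alternative 1 | (R)-1-[2,5-bis(benzyloxy)-3-methoxyphenyl]tridecan-2-ol | CCCCCCCCCCC[C@H](Cc1cc(OCc2ccccc2)cc(OC)c1OCc1ccccc1)O
A4 | alternative 2 | (R)-1-(3-hydroxy-5-methoxyphenyl)tridecan-2-yl acetate | CCCCCCCCCCC[C@H](Cc1cc(O)cc(OC)c1)OC(C)=O
A5 | alternative 3 | (R)-3-acetoxytetradecanoic acid | CCCCCCCCCCC[C@H](CC(O)=O)OC(C)=O
A6 | alternative 3 | 2-methoxy-1,4-benzoquinone | COC1=CC(=O)C=CC1=O
A7 | alternative 3 | (R)-1-(4-methoxy-3,6-dioxocyclohexa-1,4-dien-1-yl)tridecan-2-yl acetate | CCCCCCCCCCC[C@H](CC1=CC(=O)C(OC)=CC1=O)OC(C)=O
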